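**Retrosynthetic overview**
- The ring B hydroxyquinone is made last, by oxidation of the 2',4'-dihydroxy-3'-prenyl isoflavan 19, which comes from its bis-MOM ether 18.
- Ring C of 18 is opened at O1–C2: an enantioselective anti-Markovnikov (6-endo) hydroetherification of the 2-(2-arylallyl)phenol 17 forms this C–O bond, closes the pyran and sets C3.
- 17 comes from an aromatic Claisen rearrangement of the aryl 2-arylallyl ether 15; 15 comes from a Negishi coupling of the 2-bromoallyl ether 8 with the ring B arylzinc 14.
- 8 comes from the symmetric phenol 6 (1,3-dimethoxybenzene: lithiation/prenylation, then meta C–H borylation/oxidation) and 2,3-dibromopropene; 14 comes from resorcinol (MOM protection, lithiation/prenylation, second lithiation).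
- Ring order: rings A and B are bought as benzenes; ring C is the only ring formed (step 8); ring B becomes the quinone in step 10.

Assumption: the target is the (3R) enantiomer encoded in the SMILES, drawn as the 2-hydroxy-1,4-benzoquinone tautomer. Which antipode of the new chiral thiol gives (3R) cannot be predicted; it is fixed by the first run and the route is written for it.

**Step 1**
Reactants: 1 1,3-dimethoxybenzene; 2 1-bromo-3-methylbut-2-ene (prenyl bromide)
Product: 4 1,3-dimethoxy-2-(3-methylbut-2-enyl)benzene, via 2,6-dimethoxyphenyllithium 3 (not isolated)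
Conditions: n-BuLi, THF, 0 °C → rt; then 2, 0 °C → rt
Reagents that add atoms: none
Why: Directed ortho-metalation between the two methoxy groups gives 3, which is alkylated by SN2 at the primary allylic carbon of 2.

**Step 2**
Reactants: 4 1,3-dimethoxy-2-(3-methylbut-2-enyl)benzene
Product: 6 3,5-dimethoxy-4-(3-methylbut-2-enyl)phenol, via arylboronic pinacol ester 5 (not isolated)
Conditions: [Ir(OMe)(cod)]2 (1 mol %), dtbpy (2 mol %), B2pin2 (1.0 equiv), THF, 60 °C; then aq NaOH, 30% H2O2, 0 °C → rt
Reagents that add atoms: bis(pinacolato)diboron CC1(C)OB(OC1(C)C)B1OC(C)(C)C(C)(C)O1 (boron group of intermediate 5 only); hydrogen peroxide OO (phenol oxygen of 6)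
Why: Sterically controlled iridium-catalysed aromatic C–H borylation takes the only C–H not ortho to a substituent (C5, para to the prenyl group, whose hindered trisubstituted alkene is spared), and nucleophilic alkaline peroxide then turns C–B into C–OH without epoxidising the alkene.

**Step 3**
Reactants: 6 3,5-dimethoxy-4-(3-methylbut-2-enyl)phenol; 7 2,3-dibromoprop-1-ene
Product: 8 5-(2-bromoprop-2-enyloxy)-1,3-dimethoxy-2-(3-methylbut-2-enyl)benzene
Conditions: K2CO3, acetone, 56 °C
Reagents that add atoms: none
Why: Williamson ether synthesis; the phenoxide displaces the allylic bromide (SN2 and SN2' give the same product) and the vinylic bromide stays.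

**Step 4**
Reactants: 9 resorcinol
Product: 10 1,3-bis(methoxymethoxy)benzene
Conditions: NaH, DMF, 0 °C; MOMCl, 0 °C → rt
Reagents that add atoms: chloromethyl methyl ether (MOMCl) COCCl
Why: Double O-alkylation of the bis-phenoxide gives the MOM acetals, which direct both later lithiations and are removed without hydrogenation or Lewis acid.

**Step 5**
Reactants: 10 1,3-bis(methoxymethoxy)benzene; 2 1-bromo-3-methylbut-2-ene
Product: 12 1,3-bis(methoxymethoxy)-2-(3-methylbut-2-enyl)benzene, via 2,6-bis(methoxymethoxy)phenyllithium 11 (not isolated)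
Conditions: n-BuLi, THF, 0 °C → rt; CuI (10 mol %), then 2, −78 °C → rt
Reagents that add atoms: none
Why: Directed ortho-metalation at the carbon flanked by both MOM ethers, then copper-catalysed allylic alkylation at the unhindered primary carbon of prenyl bromide.

**Step 6**
Reactants: 12 1,3-bis(methoxymethoxy)-2-(3-methylbut-2-enyl)benzene; 8 5-(2-bromoprop-2-enyloxy)-1,3-dimethoxy-2-(3-methylbut-2-enyl)benzene
Product: 15 5-{2-[2,4-bis(methoxymethoxy)-3-(3-methylbut-2-enyl)phenyl]prop-2-enyloxy}-1,3-dimethoxy-2-(3-methylbut-2-enyl)benzene, via aryllithium 13 (not isolated), via arylzinc chloride 14 (not isolated)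
Conditions: n-BuLi, TMEDA, THF, −20 → 0 °C; ZnCl2, 0 °C → rt; then 8 (0.9 equiv), Pd(OAc)2 (2 mol %), SPhos (4 mol %), rt → 40 °C
Reagents that add atoms: none
Why: A second directed ortho-metalation (ortho to a MOM ether, C4), transmetalation to zinc and Negishi cross-coupling at the vinylic C–Br of 8 in one pot; oxidative addition to C–Br is much faster than ionisation of the allyl aryl ether at this temperature.

**Step 7**
Reactants: 15 the aryl 2-arylallyl ether from step 6
Product: 17 2-{2-[2,4-bis(methoxymethoxy)-3-(3-methylbut-2-enyl)phenyl]prop-2-enyl}-3,5-dimethoxy-4-(3-methylbut-2-enyl)phenol, via ortho-dienone 16 (not isolated)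
Conditions: PhNEt2, 185 °C, sealed tube, Ar
Reagents that add atoms: none
Why: Aromatic Claisen rearrangement ([3,3]-sigmatropic); the para position is blocked, the two ortho positions are equivalent and the 2-arylallyl unit maps onto itself, so one regioisomer forms after tautomerisation of 16, and the basic solvent suppresses acid-type cyclisation of the product.

**Step 8**
Reactants: 17 the 2-(2-arylallyl)phenol from step 7
Product: 18 (3R)-3-[2,4-bis(methoxymethoxy)-3-(3-methylbut-2-enyl)phenyl]-5,7-dimethoxy-6-(3-methylbut-2-enyl)-3,4-dihydro-2H-chromene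
Conditions: [Ir(dF(CF3)ppy)2(5,5'-d(CF3)bpy)]PF6 (2 mol %), chiral arenethiol ArSH* (20 mol %, antipode giving (3R)-18), 2,4,6-collidine (20 mol %), PhCF3, 450 nm LEDs, −20 °C, Ar
Reagents that add atoms: none
Why: Proposed new method: enantioselective anti-Markovnikov intramolecular hydroetherification, in which the excited trivalent iridium photocatalyst (about +1.7 V vs SCE, too weak for the prenyl alkenes at about +2.0 V) oxidises the electron-rich phenol/styrene unit of 17, the phenol oxygen closes 6-endo onto the terminal CH2 because only that mode leaves the tertiary benzylic C3 radical (the same radical results whether the hole sits on the alkene or on the phenol oxygen), and this planar radical is quenched by irreversible hydrogen-atom transfer from the pocket-shaped axially chiral thiol ArSH* = 2'-methoxy-3-(2,4,6-triisopropylphenyl)-1,1'-binaphthalene-2-thiol (S–H about 79 kcal/mol, weaker than the new C3–H, so the product is not re-abstracted and racemised), which sets C3 as (R), while divalent iridium reduces the thiyl radical back to thiolate and collidinium reprotonates it; the closest known reaction types are the racemic photoredox/thiol anti-Markovnikov hydroetherification of alkenols and enantioselective hydrogen-atom transfer from chiral thiols to prochiral carbon radicals, and their combination with a phenol nucleophile and a chiral arenethiol is untested.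

**Step 9**
Reactants: 18 the (3R)-bis-MOM isoflavan from step 8
Product: 19 4-[(3R)-5,7-dimethoxy-6-(3-methylbut-2-enyl)-3,4-dihydro-2H-chromen-3-yl]-2-(3-methylbut-2-enyl)benzene-1,3-diol
Conditions: 3 M aq HCl (5 equiv), MeOH/THF, 40 °C
Reagents that add atoms: none
Why: Acid-catalysed acetal exchange with methanol removes both MOM groups as dimethoxymethane under conditions milder than those that cyclise ortho-prenylphenols, and C3 is not touched.

**Step 10**
Reactants: 19 the (3R)-resorcinol from step 9
Product: 20 2-[(3R)-5,7-dimethoxy-6-(3-methylbut-2-enyl)-3,4-dihydro-2H-chromen-3-yl]-5-hydroxy-6-(3-methylbut-2-enyl)cyclohexa-2,5-diene-1,4-dione (target)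
Conditions: (KSO3)2NO (2.5 equiv), KH2PO4 buffer (pH 6), acetone/H2O, 0 °C → rt
Reagents that add atoms: potassium nitrosodisulfonate [K+].[K+].[O-]S(=O)(=O)N([O])S(=O)(=O)[O-] (the new quinone oxygen)
Why: Teuber oxidation; the only free position ortho or para to a hydroxyl in ring B is C5' (para to 2'-OH, ortho to 4'-OH), so oxygen enters there and gives the 2-hydroxy-1,4-benzoquinone, while the fully etherified ring A is inert and C3 is not epimerised at pH 6.

**Compound list**
1 | 1,3-dimethoxybenzene | COc1cccc(OC)c1 | starting material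
2 | 1-bromo-3-methylbut-2-ene (prenyl bromide) | CC(C)=CCBr | starting material
3 | 2,6-dimethoxyphenyllithium (formed in the flask) | [Li]c1c(OC)cccc1OC | intermediate
4 | 1,3-dimethoxy-2-(3-methylbut-2-enyl)benzene | COc1cccc(OC)c1CC=C(C)C | intermediate
5 | 2-[3,5-dimethoxy-4-(3-methylbut-2-enyl)phenyl]-4,4,5,5-tetramethyl-1,3,2-dioxaborolane (formed in the flask) | COc1cc(B2OC(C)(C)C(C)(C)O2)cc(OC)c1CC=C(C)C | intermediate
6 | 3,5-dimethoxy-4-(3-methylbut-2-enyl)phenol | COc1cc(O)cc(OC)c1CC=C(C)C | intermediate
7 | 2,3-dibromoprop-1-ene | C=C(Br)CBr | starting material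
8 | 5-(2-bromoprop-2-enyloxy)-1,3-dimethoxy-2-(3-methylbut-2-enyl)benzene | COc1cc(OCC(Br)=C)cc(OC)c1CC=C(C)C | intermediate
9 | resorcinol (benzene-1,3-diol) | Oc1cccc(O)c1 | starting material
10 | 1,3-bis(methoxymethoxy)benzene | COCOc1cccc(OCOC)c1 | intermediate
11 | 2,6-bis(methoxymethoxy)phenyllithium (formed in the flask) | [Li]c1c(OCOC)cccc1OCOC | intermediate
12 | 1,3-bis(methoxymethoxy)-2-(3-methylbut-2-enyl)benzene | COCOc1cccc(OCOC)c1CC=C(C)C | intermediate
13 | [2,4-bis(methoxymethoxy)-3-(3-methylbut-2-enyl)phenyl]lithium (formed in the flask) | [Li]c1ccc(OCOC)c(CC=C(C)C)c1OCOC | intermediate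
14 | [2,4-bis(methoxymethoxy)-3-(3-methylbut-2-enyl)phenyl]zinc chloride (formed in the flask) | Cl[Zn]c1ccc(OCOC)c(CC=C(C)C)c1OCOC | intermediate
15 | 5-{2-[2,4-bis(methoxymethoxy)-3-(3-methylbut-2-enyl)phenyl]prop-2-enyloxy}-1,3-dimethoxy-2-(3-methylbut-2-enyl)benzene | COc1cc(OCC(=C)c2ccc(OCOC)c(CC=C(C)C)c2OCOC)cc(OC)c1CC=C(C)C | intermediate
16 | 6-{2-[2,4-bis(methoxymethoxy)-3-(3-methylbut-2-enyl)phenyl]prop-2-enyl}-3,5-dimethoxy-4-(3-methylbut-2-enyl)cyclohexa-2,4-dien-1-one (racemic Claisen dienone, formed in the flask) | O=C1C=C(OC)C(CC=C(C)C)=C(OC)C1CC(=C)c2ccc(OCOC)c(CC=C(C)C)c2OCOC | intermediate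
17 | 2-{2-[2,4-bis(methoxymethoxy)-3-(3-methylbut-2-enyl)phenyl]prop-2-enyl}-3,5-dimethoxy-4-(3-methylbut-2-enyl)phenol | COc1cc(O)c(CC(=C)c2ccc(OCOC)c(CC=C(C)C)c2OCOC)c(OC)c1CC=C(C)C | intermediate
18 | (3R)-3-[2,4-bis(methoxymethoxy)-3-(3-methylbut-2-enyl)phenyl]-5,7-dimethoxy-6-(3-methylbut-2-enyl)-3,4-dihydro-2H-chromene | COc1cc2c(c(OC)c1CC=C(C)C)C[C@H](c3ccc(OCOC)c(CC=C(C)C)c3OCOC)CO2 | intermediate
19 | 4-[(3R)-5,7-dimethoxy-6-(3-methylbut-2-enyl)-3,4-dihydro-2H-chromen-3-yl]-2-(3-methylbut-2-enyl)benzene-1,3-diol | COc1cc2c(c(OC)c1CC=C(C)C)C[C@H](c3ccc(O)c(CC=C(C)C)c3O)CO2 | intermediate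
20 | 2-[(3R)-5,7-dimethoxy-6-(3-methylbut-2-enyl)-3,4-dihydro-2H-chromen-3-yl]-5-hydroxy-6-(3-methylbut-2-enyl)cyclohexa-2,5-diene-1,4-dione | COc1cc2c(c(OC)c1CC=C(C)C)C[C@H](C1=CC(=O)C(O)=C(CC=C(C)C)C1=O)CO2 | target

**Step count**
Total steps: 10. Longest linear sequence: 8 (steps 1, 2, 3, 6, 7, 8, 9, 10 from 1,3-dimethoxybenzene).

**Three steps most likely to fail**

Step 8 (the proposed new reaction) is the most likely to fail. The chiral arenethiol may give low ee. Thiyl radicals can add to the 1,1-disubstituted or prenyl alkenes. The oxidised phenol may couple instead of cyclising. Trace acid would give the Markovnikov 2-aryl-2-methyl-dihydrobenzofuran. The fallback uses only known chemistry, sets out from 17 and comes back at 18. Copper-catalysed enantioselective hydroboration of the 1,1-disubstituted aryl alkene (CuCl, NaOt-Bu, chiral N-heterocyclic carbene or bisphosphine ligand, B2pin2, MeOH, THF) gives the (R)-alkylboronic pinacol ester F1, with C3 set in the copper–boryl addition step and the ligand antipode chosen for (R). Oxidation with NaBO3·4H2O gives the (R)-primary alcohol F2. A Mitsunobu closure of the phenol onto the primary alcohol (PPh3, diisopropyl azodicarboxylate, THF, 0 °C) then forms O1–C2 without touching C3 and gives 18. This costs two extra steps.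

Step 7 (Claisen at 185 °C on the fully loaded ether) is the second risk. The hindered 2-arylallyl group may rearrange slowly, and the product can cyclise thermally onto its styrene. The fallback sets out from 8 (with 13 from step 6) and comes back at 17. It moves the sigmatropic step to the small, robust ether and attaches ring B afterwards under mild conditions. Heating 8 in PhNEt2 at 190 °C gives, through the ortho-dienone F3, the 2-(2-bromoprop-2-enyl)phenol F4. Aryllithium 13 is quenched with 2-isopropoxy-4,4,5,5-tetramethyl-1,3,2-dioxaborolane to give the arylboronic pinacol ester F5. Suzuki coupling of F4 with F5 (Pd(dppf)Cl2, K3PO4, dioxane/H2O, 70 °C; the free phenol is tolerated) gives 17.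

Step 10 (final oxidation on the most valuable material) is the third risk. Possible problems are over-oxidation, radical attack on the prenyl groups, or base-induced epimerisation of C3 through a quinone methide. The fallback sets out from 19 and comes back at 20. It replaces the radical oxidant by a two-electron ortho-oxygenation with a purifiable reduced intermediate. 2-Iodoxybenzoic acid in DMF at rt oxygenates the only free position ortho to 4'-OH (C5') and gives the ortho-quinone tautomer F6. Na2S2O4 in the same flask reduces it to the benzene-1,2,4-triol F7, which is freed from iodine by-products by a bicarbonate wash under argon. Air in pH 7 buffer/EtOAc then reoxidises F7 cleanly to 20.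

**Further compounds**
F1 | step 8 | 2-{(2R)-2-[2,4-bis(methoxymethoxy)-3-(3-methylbut-2-enyl)phenyl]-3-(4,4,5,5-tetramethyl-1,3,2-dioxaborolan-2-yl)propyl}-3,5-dimethoxy-4-(3-methylbut-2-enyl)phenol | COc1cc(O)c(C[C@H](c3ccc(OCOC)c(CC=C(C)C)c3OCOC)CB2OC(C)(C)C(C)(C)O2)c(OC)c1CC=C(C)C
F2 | step 8 | 2-{(2R)-2-[2,4-bis(methoxymethoxy)-3-(3-methylbut-2-enyl)phenyl]-3-hydroxypropyl}-3,5-dimethoxy-4-(3-methylbut-2-enyl)phenol | COc1cc(O)c(C[C@H](c3ccc(OCOC)c(CC=C(C)C)c3OCOC)CO)c(OC)c1CC=C(C)C
F3 | step 7 | 6-(2-bromoprop-2-enyl)-3,5-dimethoxy-4-(3-methylbut-2-enyl)cyclohexa-2,4-dien-1-one (racemic, formed in the flask) | O=C1C=C(OC)C(CC=C(C)C)=C(OC)C1CC(Br)=C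
F4 | step 7 | 2-(2-bromoprop-2-enyl)-3,5-dimethoxy-4-(3-methylbut-2-enyl)phenol | COc1cc(O)c(CC(Br)=C)c(OC)c1CC=C(C)C
F5 | step 7 | 2-[2,4-bis(methoxymethoxy)-3-(3-methylbut-2-enyl)phenyl]-4,4,5,5-tetramethyl-1,3,2-dioxaborolane | CC1(C)OB(OC1(C)C)c2ccc(OCOC)c(CC=C(C)C)c2OCOC
F6 | step 10 | 4-[(3R)-5,7-dimethoxy-6-(3-methylbut-2-enyl)-3,4-dihydro-2H-chromen-3-yl]-5-hydroxy-6-(3-methylbut-2-enyl)cyclohexa-3,5-diene-1,2-dione (ortho-quinone tautomer of 20, formed in the flask) | COc1cc2c(c(OC)c1CC=C(C)C)C[C@H](C3=CC(=O)C(=O)C(CC=C(C)C)=C3O)CO2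
F7 | step 10 | 5-[(3R)-5,7-dimethoxy-6-(3-methylbut-2-enyl)-3,4-dihydro-2H-chromen-3-yl]-3-(3-methylbut-2-enyl)benzene-1,2,4-triol | COc1cc2c(c(OC)c1CC=C(C)C)C[C@H](c3cc(O)c(O)c(CC=C(C)C)c3O)CO2
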